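## Retrosynthetic overview

1. Target ⇐ ester-to-carbinol reduction of the (5R)-tetrahydroquinolone 2-carboxylate.
2. C5 stereocentre ⇐ enantioselective hydrogenation of the benzo ring of a flat, achiral 5-octyl-N-methoxy-4-quinolone; this is the only stereo-setting event.
3. 5-Octyl group ⇐ Negishi coupling at a 5-chloroquinolone.
4. N-Methoxy-4-pyridone ring ⇐ methoxyamine condensation and intramolecular SNAr on an aryl 2,4-diketo ester.
5. Diketo ester ⇐ oxalate Claisen on an α-methoxy aryl ketone ⇐ ortho-lithiation of 1-chloro-3-fluorobenzene. Ring order: the benzene ring comes from the feedstock, the pyridone ring is the only ring formed (step 3), and the benzene ring is saturated to the carbocycle in step 5.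

Assumption: the sense of induction in step 5 cannot be predicted from precedent, so the ligand antipode named there is taken to give (R); if the first run gives (S), the other commercial antipode is used with no other change.

## Route

Step 1
Reactants: 1 1-chloro-3-fluorobenzene; 2 N,2-dimethoxy-N-methylacetamide
Product: 4 1-(2-chloro-6-fluorophenyl)-2-methoxyethan-1-one, via (2-chloro-6-fluorophenyl)lithium 3 (not isolated)
Conditions: n-BuLi, THF, −78 °C, 1 h; then 2, −78 → −40 °C; aq NH4Cl
Reagents that add atoms: none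
Why: Directed ortho-lithiation removes the most acidic proton (flanked by F and Cl), and the aryllithium adds once to the Weinreb amide through a stable chelated tetrahedral intermediate that gives the ketone only on quench; −78 °C prevents aryne formation.

Step 2
Reactants: 4 1-(2-chloro-6-fluorophenyl)-2-methoxyethan-1-one; 5 dimethyl oxalate
Product: 6 methyl 4-(2-chloro-6-fluorophenyl)-3-methoxy-2,4-dioxobutanoate
Conditions: LiHMDS (2.2 equiv), THF, −78 °C; then 5, −78 → 0 °C; 1 M HCl
Reagents that add atoms: none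
Why: Crossed Claisen condensation in which the ketone has a single enolisable site, the oxalate cannot enolise and deprotonation of the tricarbonyl product drives the reaction; keeping it at or below 0 °C avoids O-cyclisation onto the C–F bond.

Step 3
Reactants: 6 methyl 4-(2-chloro-6-fluorophenyl)-3-methoxy-2,4-dioxobutanoate
Product: 8 methyl 5-chloro-1,3-dimethoxy-4-oxo-1,4-dihydroquinoline-2-carboxylate, via O-methyl oxime 7 (not isolated)
Conditions: MeONH2·HCl, NaOAc, MeOH, 40 °C; evaporate; then K2CO3, DMF, 80 °C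
Reagents that add atoms: O-methylhydroxylamine hydrochloride, CON.Cl
Why: Methoxyamine condenses at the α-keto ester carbonyl (the aryl ketone is shielded by two ortho substituents), and the deprotonated N-methoxy enamine tautomer then closes the ring by intramolecular SNAr at the fluorine ortho to the ketone (Grohe–Heitzer-type quinolone synthesis), fluoride leaving much faster than chloride.

Step 4
Reactants: 8 methyl 5-chloro-1,3-dimethoxy-4-oxo-1,4-dihydroquinoline-2-carboxylate; 9 n-octylzinc bromide
Product: 10 methyl 1,3-dimethoxy-5-octyl-4-oxo-1,4-dihydroquinoline-2-carboxylate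
Conditions: Pd-PEPPSI-IPr (2 mol %), 9 (1.5 equiv, 0.5 M in THF), THF/NMP 2:1, 50 °C
Reagents that add atoms: none
Why: Negishi sp2–sp3 cross-coupling in which the peri carbonyl activates C5–Cl for oxidative addition, the bulky NHC–Pd catalyst suppresses β-hydride elimination and the organozinc tolerates the ester, the pyridone and the N–OMe group.

Step 5
Reactants: 10 methyl 1,3-dimethoxy-5-octyl-4-oxo-1,4-dihydroquinoline-2-carboxylate
Product: 11 methyl (5R)-1,3-dimethoxy-5-octyl-4-oxo-1,4,5,6,7,8-hexahydroquinoline-2-carboxylate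
Conditions: [Ru(cod)(2-methylallyl)2] (5 mol %), (R,R)-SINpEt·HBF4 (10 mol %), KOtBu (12 mol %), n-hexane, 70 °C (catalyst preformation); then 10, H2 (100 bar), n-hexane/Et2O, 30 °C
Reagents that add atoms: none
Why: Proposed new method: a chiral Ru–NHC hydride binds the benzo ring η6 on one enantioface and delivers two H2 syn to C5–C8, while the C4a=C8a bond stays because it belongs to the fully substituted N-methoxy-4-pyridone (a vinylogous amide that is not reduced), so the face chosen by the catalyst pocket fixes C5 as R, the octyl group next to the ring fusion being the stereo-differentiating element; the closest known reaction types are Ru–NHC carbocycle-selective asymmetric hydrogenation of quinoxalines, Ru–PhTRAP carbocycle-selective asymmetric hydrogenation of 8-substituted quinolines and racemic Pt/acid hydrogenation of 4-quinolones to 5,6,7,8-tetrahydro-4-quinolones, and the N–OMe bond is expected to survive as N-alkoxy amides do under homogeneous Ru/H2.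

Step 6
Reactants: 11 methyl (5R)-1,3-dimethoxy-5-octyl-4-oxo-1,4,5,6,7,8-hexahydroquinoline-2-carboxylate
Product: 12 (5R)-2-(hydroxymethyl)-1,3-dimethoxy-5-octyl-5,6,7,8-tetrahydroquinolin-4(1H)-one
Conditions: LiBH4 (2 equiv), THF, 0 °C → rt; aq NH4Cl
Reagents that add atoms: none
Why: Chemoselective borohydride reduction of the electron-poor 2-carboxylate to the primary alcohol; the vinylogous-amide carbonyl and N–OMe are inert to LiBH4 and C5–H is not enolisable, so the stereocentre is untouched.

## Compound list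

1 | 1-chloro-3-fluorobenzene | Fc1cccc(Cl)c1 | starting material
2 | N,2-dimethoxy-N-methylacetamide | COCC(=O)N(C)OC | starting material
3 | (2-chloro-6-fluorophenyl)lithium | [Li]c1c(F)cccc1Cl | intermediate
4 | 1-(2-chloro-6-fluorophenyl)-2-methoxyethan-1-one | COCC(=O)c1c(F)cccc1Cl | intermediate
5 | dimethyl oxalate | COC(=O)C(=O)OC | starting material
6 | methyl 4-(2-chloro-6-fluorophenyl)-3-methoxy-2,4-dioxobutanoate | COC(=O)C(=O)C(OC)C(=O)c1c(F)cccc1Cl | intermediate
7 | methyl 4-(2-chloro-6-fluorophenyl)-3-methoxy-2-(methoxyimino)-4-oxobutanoate (E/Z mixture) | COC(=O)C(=NOC)C(OC)C(=O)c1c(F)cccc1Cl | intermediate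
8 | methyl 5-chloro-1,3-dimethoxy-4-oxo-1,4-dihydroquinoline-2-carboxylate | COC(=O)c1c(OC)c(=O)c2c(Cl)cccc2n1OC | intermediate
9 | n-octylzinc bromide | CCCCCCCC[Zn]Br | starting material
10 | methyl 1,3-dimethoxy-5-octyl-4-oxo-1,4-dihydroquinoline-2-carboxylate | CCCCCCCCc1cccc2c1c(=O)c(OC)c(C(=O)OC)n2OC | intermediate
11 | methyl (5R)-1,3-dimethoxy-5-octyl-4-oxo-1,4,5,6,7,8-hexahydroquinoline-2-carboxylate | CCCCCCCC[C@@H]1CCCc2c1c(=O)c(OC)c(C(=O)OC)n2OC | intermediate
12 | (5R)-2-(hydroxymethyl)-1,3-dimethoxy-5-octyl-5,6,7,8-tetrahydroquinolin-4(1H)-one | CCCCCCCC[C@@H]1CCCc2c1c(=O)c(OC)c(CO)n2OC | target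

## Step count and risks

Total step count: 6. Longest linear sequence: 6.

Steps most likely to fail:

**Step 5 (asymmetric hydrogenation of the benzo ring).** The risks are N–OMe hydrogenolysis, low conversion and low ee on a substrate class without direct precedent. The fallback sets out from 6 and comes back at 11. It moves the dearomatisation to an N–O-free 4-methoxyquinoline, the class with direct precedent, and installs the N–OMe afterwards. Condensing 6 with NH4OAc (EtOH/AcOH, 60 °C) gives methyl 2-amino-4-(2-chloro-6-fluorophenyl)-3-methoxy-4-oxobut-2-enoate F1. This closes with K2CO3 in DMF to methyl 5-chloro-3-methoxy-4-oxo-1,4-dihydroquinoline-2-carboxylate F2. O-Methylation with MeI/Ag2CO3 in toluene gives methyl 5-chloro-3,4-dimethoxyquinoline-2-carboxylate F3. Negishi coupling with 9 gives methyl 3,4-dimethoxy-5-octylquinoline-2-carboxylate F4. Carbocycle-selective hydrogenation with [Ru(cod)(2-methylallyl)2]/PhTRAP under H2 (50 bar) gives methyl (5R)-3,4-dimethoxy-5-octyl-5,6,7,8-tetrahydroquinoline-2-carboxylate F5. mCPBA converts this to methyl (5R)-3,4-dimethoxy-5-octyl-5,6,7,8-tetrahydroquinoline-2-carboxylate 1-oxide F6. Heating F6 with MeI in MeCN (60 °C, sealed) methylates the N-oxide oxygen to (5R)-1,3,4-trimethoxy-2-(methoxycarbonyl)-5-octyl-5,6,7,8-tetrahydroquinolin-1-ium iodide F7, and iodide then removes the 4-O-methyl group to give 11.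

**Step 3 (oxime ether formation and SNAr ring closure).** The risks are attack of methoxyamine at the wrong carbonyl, cleavage of the tricarbonyl, and chromone formation. The fallback sets out from 4 and comes back at 8. It forms the N-methoxyquinolone first by the classical enaminone sequence and adds the C2 carbon afterwards. Heating 4 with DMF dimethyl acetal (neat, 100 °C) gives 1-(2-chloro-6-fluorophenyl)-3-(dimethylamino)-2-methoxyprop-2-en-1-one F8. Amine exchange with MeONH2·HCl in EtOH gives 1-(2-chloro-6-fluorophenyl)-2-methoxy-3-(methoxyamino)prop-2-en-1-one F9. K2CO3 in DMF at 80 °C closes it to 5-chloro-1,3-dimethoxyquinolin-4(1H)-one F10. Deprotonation at C2 with LDA (THF, −78 °C), directed by the N–OMe and 3-OMe groups, gives (5-chloro-1,3-dimethoxy-4-oxo-1,4-dihydroquinolin-2-yl)lithium F11, which is trapped with methyl chloroformate to give 8.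

**Step 4 (alkyl Negishi at the hindered peri C–Cl with N–OMe present).** The risks are reduction instead of coupling and Pd insertion into N–O. The fallback sets out from 4 and comes back at 10. It makes the C–octyl bond on the uncongested monocyclic arene before the heterocycle exists. Negishi coupling of 4 with 9 (Pd-PEPPSI-IPr; C–F is inert) gives 1-(2-fluoro-6-octylphenyl)-2-methoxyethan-1-one F12. Claisen condensation with 5 (LiHMDS, THF) gives methyl 4-(2-fluoro-6-octylphenyl)-3-methoxy-2,4-dioxobutanoate F13. MeONH2·HCl/NaOAc converts this to methyl 4-(2-fluoro-6-octylphenyl)-3-methoxy-2-(methoxyimino)-4-oxobutanoate F14, which cyclises with K2CO3 in DMF to give 10.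

Further compounds
F1 | step 5 | methyl 2-amino-4-(2-chloro-6-fluorophenyl)-3-methoxy-4-oxobut-2-enoate | COC(=O)C(N)=C(OC)C(=O)c1c(F)cccc1Cl
F2 | step 5 | methyl 5-chloro-3-methoxy-4-oxo-1,4-dihydroquinoline-2-carboxylate | COC(=O)c1[nH]c2cccc(Cl)c2c(=O)c1OC
F3 | step 5 | methyl 5-chloro-3,4-dimethoxyquinoline-2-carboxylate | COC(=O)c1nc2cccc(Cl)c2c(OC)c1OC
F4 | step 5 | methyl 3,4-dimethoxy-5-octylquinoline-2-carboxylate | CCCCCCCCc1cccc2nc(C(=O)OC)c(OC)c(OC)c12
F5 | step 5 | methyl (5R)-3,4-dimethoxy-5-octyl-5,6,7,8-tetrahydroquinoline-2-carboxylate | CCCCCCCC[C@@H]1CCCc2nc(C(=O)OC)c(OC)c(OC)c21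
F6 | step 5 | methyl (5R)-3,4-dimethoxy-5-octyl-5,6,7,8-tetrahydroquinoline-2-carboxylate 1-oxide | CCCCCCCC[C@@H]1CCCc2c1c(OC)c(OC)c(C(=O)OC)[n+]2[O-]
F7 | step 5 | (5R)-1,3,4-trimethoxy-2-(methoxycarbonyl)-5-octyl-5,6,7,8-tetrahydroquinolin-1-ium iodide | CCCCCCCC[C@@H]1CCCc2c1c(OC)c(OC)c(C(=O)OC)[n+]2OC.[I-]
F8 | step 3 | 1-(2-chloro-6-fluorophenyl)-3-(dimethylamino)-2-methoxyprop-2-en-1-one | CN(C)C=C(OC)C(=O)c1c(F)cccc1Cl
F9 | step 3 | 1-(2-chloro-6-fluorophenyl)-2-methoxy-3-(methoxyamino)prop-2-en-1-one | CONC=C(OC)C(=O)c1c(F)cccc1Cl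
F10 | step 3 | 5-chloro-1,3-dimethoxyquinolin-4(1H)-one | COc1cn(OC)c2cccc(Cl)c2c1=O
F11 | step 3 | (5-chloro-1,3-dimethoxy-4-oxo-1,4-dihydroquinolin-2-yl)lithium | COc1c([Li])n(OC)c2cccc(Cl)c2c1=O
F12 | step 4 | 1-(2-fluoro-6-octylphenyl)-2-methoxyethan-1-one | CCCCCCCCc1cccc(F)c1C(=O)COC
F13 | step 4 | methyl 4-(2-fluoro-6-octylphenyl)-3-methoxy-2,4-dioxobutanoate | CCCCCCCCc1cccc(F)c1C(=O)C(OC)C(=O)C(=O)OC
F14 | step 4 | methyl 4-(2-fluoro-6-octylphenyl)-3-methoxy-2-(methoxyimino)-4-oxobutanoate | CCCCCCCCc1cccc(F)c1C(=O)C(OC)C(=NOC)C(=O)OC
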